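The data stem from a simulated flask on assumed constants.

If the end of a flask of solid monomer is its whole charge in chains, I must reckon how fast the fraction climbs, and the earlier runs climb nearly straight, apparently zero order, up to 76.9% in the west run.

| flask | solid monomer | initiator | temperature | remark | time |
|---|---|---|---|---|---|
| south | 0.52 M | 2.5 mol% | 40 °C | run made earlier |  |
| north-west | 0.81 M | 2.5 mol% | 52 °C | run made earlier |  |
| west | 0.37 M | 5 mol% | 40 °C | run made earlier |  |
| Saturday's | 0.37 M | 2.5 mol% | 60 °C |  | 50 min |
| Sunday's | 0.37 M | 2.5 mol% | 45 °C |  | 50 min |
- south (time / min: monomer in chains / %): 20.0: 7.7; 50.0: 14.7; 120: 41.0; 150: 46.7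
- north-west (time / min: monomer in chains / %): 15.0: 4.9; 30.0: 10.1; 50.0: 18.4; 60.0: 20.5
- west (time / min: monomer in chains / %): 40.0: 20.1; 80.0: 42.1; 150: 76.9

(each reading ± 1 percentage point)
- the best flask by amount of monomer in chains, in percent of the solid monomer charged; "all alike" if 1.5 percentage points covers them all (Saturday's / Sunday's / all alike)
- amount of monomer in chains at the end, in percent of the solid monomer charged, Saturday's
- amount of monomer in chains at the end, in percent of the solid monomer charged, Sunday's
- given per volume of solution although it is solid: solid monomer
- what was read earlier has a scatter of 1 percentage point, one standard deviation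
- at the start none of the solid monomer is in solution

I read each run's last point as a fill time, the minutes its line would need for the whole charge. Assuming the absolute rate goes as the square root of the initiator concentration, the fill time goes as the square root of charge over loading. Brought to 0.37 M and 2.5 mol%, the south run gives 271 min and the west run 276 min, two different flasks at 40 °C with a mean of 273 min, while the north-west run gives 198 min at 52 °C. Carrying that ratio on exponentially in temperature, Saturday's fill time, the minutes its line needs for the whole charge, is 159 min and Sunday's is 239 min, so 50 min carries them to 31.4% and 20.9%.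

The weak link is that one temperature ratio, which hangs on a single reading with a scatter of 1 percentage point. Taking the north-west reading at 50.0 min instead gives 184 min, hence 35.5% and 21.6%, and Saturday's stays ahead by more than 1.5 points.

The forecast, built on “a saturated solution fed by solid”, says 32% for Saturday's and 21.5% for Sunday's, a little above my first figures, with Saturday's best.

The flask gives 28.9% for Saturday's and 25.5% for Sunday's, with Saturday's best.

    free monomer + growing radical → monomer in chains + growing radical, rate k1*[growing radical]*[free monomer] (k = 36000 L mol⁻¹ s⁻¹, Ea = 32.0 kJ mol⁻¹)
    solid monomer ⇌ free monomer, rate k2*(cs2 - [free monomer]) while solid is left; crystals form when [free monomer] > cs2 (solubility = 0.120 M, k = 7.10 × 10⁻⁴ s⁻¹)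
    2 growing radical → dead chain (k = 8.00 × 10⁸ L mol⁻¹ s⁻¹, Ea = 11.0 kJ mol⁻¹)
    initiator → 2 initiating radical (k = 6.30 × 10⁻⁴ s⁻¹, Ea = 106 kJ mol⁻¹)
    free monomer + initiating radical → growing radical + monomer in chains (k = 5.00 × 10⁵ L mol⁻¹ s⁻¹, Ea = 31.0 kJ mol⁻¹)
    monomer in chains → over-reaction product (k = 2.90 × 10⁻⁴ s⁻¹, Ea = 91.0 kJ mol⁻¹)
    (constants at 60 °C)

In Saturday's flask at 50.0 min, the half-life of monomer in chains by over-reaction is 40 min, shorter than the run's 50 min, a loss the fill time does not hold. Kept at 75 °C, Saturday's flask has a fill time carried on to 106 min, promising 47.2%, and it gives 3.87%, with monomer in chains and over-reaction product together at 27.3%, less than that promise, and 0.0054% of its initiator left.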